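The guaiacyl ring is cut from C2 of the dihydrofuran ring. C2 (bonded to O1) and C3 (bearing the CH2OH carbon) are read as the β- and α-carbons of a vinylogous carbonate, so the precursor is a flat, achiral, fully aromatic ethyl 5-bromo-7-methoxybenzofuran-3-carboxylate. One rhodium-catalysed, ligand-controlled dearomative 1,4-arylation adds the aryl group to C2, sets C2 and, after equilibration of the enolisable C3, the trans-2,3 relationship. The phenol travels as an acetate that the ester reduction removes; the C5 bromide then takes the propenal chain by Suzuki coupling. Four steps, no separate deprotection.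

Key step: step 2

One calibration run on this new acceptor settles which enantiomer of the diene ligand to use. Ph-bod = 2,5-diphenylbicyclo[2.2.2]octa-2,5-diene.

Step 1
Reactants: 1 5-bromo-2-hydroxy-3-methoxybenzaldehyde; 2 ethyl diazoacetate
Product: 4 ethyl 5-bromo-7-methoxy-1-benzofuran-3-carboxylate, via hemiacetal 3 (not isolated)
Conditions: HBF4·OEt2 (10 mol%), CH2Cl2, rt; then conc. H2SO4, rt
Reagents that add atoms: none
Why: Acid-promoted addition of the diazo ester to the aldehyde, 1,2-aryl shift with loss of N2 to the 2-aryl-3-oxopropanoate, closure of the phenol onto the formyl carbon (hemiacetal 3) and acid dehydration to the aromatic furan, a known one-flask benzofuran-3-carboxylate synthesis from salicylaldehydes; no stereocenter.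

Step 2
Reactants: 4 ethyl 5-bromo-7-methoxy-1-benzofuran-3-carboxylate; 5 2-methoxy-4-(4,4,5,5-tetramethyl-1,3,2-dioxaborolan-2-yl)phenyl acetate
Product: 7 ethyl (2R,3R)-2-(4-acetoxy-3-methoxyphenyl)-5-bromo-7-methoxy-2,3-dihydro-1-benzofuran-3-carboxylate (trans), via cis ester 6 (not isolated)
Conditions: [RhCl(Ph-bod)]2 (2.5 mol%, the enantiomer that furnishes the (2R)-adduct), KOH (10 mol%), 5 (2 equiv), dioxane/H2O (10:1), argon, 60 °C; then DBU (0.2 equiv), CH2Cl2, rt
Reagents that add atoms: none
Why: Proposed new method: transmetalation of 5 to the hydroxorhodium–diene complex gives an aryl–rhodium species that coordinates the C2=C3 bond of 4, a β-aryloxy acrylate locked in the furan ring, and inserts with the aryl group going to C2 and rhodium to C3 as an oxa-π-allyl (ester enolate conjugated with ring A), which water protonates to release the dihydrobenzofuran and return Rh–OH. The closest known reaction type is the Hayashi–Miyaura asymmetric 1,4-addition of arylboron reagents to chromones and coumarins (benzo-fused β-aryloxy and β-aryl acceptors), together with dearomative Michael additions to nitrobenzofurans; the new element is that the acceptor double bond belongs to an aromatic furan ring, whose modest resonance energy should be repaid by the new C–C bond. No ring is closed. C2 is set by the twofold-symmetric diene ligand, which should differentiate the two faces of the flat benzofuran at the insertion step; C3 is expected to be protonated first mainly anti to the new aryl group (cis ester 6) and is then equilibrated through the ester enolate with catalytic DBU to the more stable trans ester 7, the acetate blocking any quinone-methide opening that could touch C2. The step needs regioselectivity (aryl to C2), secured because the ester polarisation and the placing of rhodium as a stabilised enolate point the same way, and chemoselectivity, secured because aryl species of monovalent rhodium do not insert into the C5–Br bond and the near-neutral medium (only catalytic KOH) should spare the acetate.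

Step 3
Reactants: 7 ethyl (2R,3R)-2-(4-acetoxy-3-methoxyphenyl)-5-bromo-7-methoxy-2,3-dihydro-1-benzofuran-3-carboxylate
Product: 8 4-[(2R,3S)-5-bromo-3-(hydroxymethyl)-7-methoxy-2,3-dihydro-1-benzofuran-2-yl]-2-methoxyphenol
Conditions: i-Bu2AlH (6 equiv), toluene, −78 → 0 °C; aq. KNaC4H4O6 work-up
Reagents that add atoms: none
Why: Aluminium hydride reduction of the ethyl ester to the primary alcohol and of the aryl acetate to the phenol in one operation, a reduction known for phenolic dihydrobenzofuran-3-carboxylates; neither stereocenter is touched (the descriptor at C3 changes only by priority), and the phenol stays bound as a covalent aluminium aryloxide until work-up.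

Step 4
Reactants: 8 4-[(2R,3S)-5-bromo-3-(hydroxymethyl)-7-methoxy-2,3-dihydro-1-benzofuran-2-yl]-2-methoxyphenol; 9 2-[(E)-3,3-diethoxyprop-1-enyl]-4,4,5,5-tetramethyl-1,3,2-dioxaborolane
Product: 11 balanophonin, via diethyl acetal 10 (not isolated)
Conditions: Pd(OAc)2 (3 mol%), SPhos (6 mol%), K3PO4 (3 equiv), THF/H2O (10:1), 50 °C; then 1 M HCl, THF, rt
Reagents that add atoms: water, O
Why: Suzuki–Miyaura coupling of the aryl bromide with the (E)-alkenylboronate (alkene geometry retained, free phenol and alcohol tolerated) followed by mild acid hydrolysis of the diethyl acetal to the (E)-enal; no stereocenter is formed and C3 is no longer enolisable.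

Compound list
1 | 5-bromo-2-hydroxy-3-methoxybenzaldehyde | COc1cc(Br)cc(C=O)c1O | starting material
2 | ethyl diazoacetate | CCOC(=O)C=[N+]=[N-] | starting material
3 | ethyl 5-bromo-2-hydroxy-7-methoxy-2,3-dihydro-1-benzofuran-3-carboxylate (hemiacetal, stereoisomer mixture) | CCOC(=O)C1C(O)Oc2c(OC)cc(Br)cc12 | intermediate
4 | ethyl 5-bromo-7-methoxy-1-benzofuran-3-carboxylate | CCOC(=O)c1coc2c(OC)cc(Br)cc12 | intermediate
5 | 2-methoxy-4-(4,4,5,5-tetramethyl-1,3,2-dioxaborolan-2-yl)phenyl acetate | COc1cc(B2OC(C)(C)C(C)(C)O2)ccc1OC(C)=O | starting material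
6 | ethyl (2R,3S)-2-(4-acetoxy-3-methoxyphenyl)-5-bromo-7-methoxy-2,3-dihydro-1-benzofuran-3-carboxylate (cis) | COc1cc([C@@H]2Oc3c(OC)cc(Br)cc3[C@@H]2C(=O)OCC)ccc1OC(C)=O | intermediate
7 | ethyl (2R,3R)-2-(4-acetoxy-3-methoxyphenyl)-5-bromo-7-methoxy-2,3-dihydro-1-benzofuran-3-carboxylate (trans) | COc1cc([C@@H]2Oc3c(OC)cc(Br)cc3[C@H]2C(=O)OCC)ccc1OC(C)=O | intermediate
8 | 4-[(2R,3S)-5-bromo-3-(hydroxymethyl)-7-methoxy-2,3-dihydro-1-benzofuran-2-yl]-2-methoxyphenol | COc1cc([C@@H]2Oc3c(OC)cc(Br)cc3[C@H]2CO)ccc1O | intermediate
9 | 2-[(E)-3,3-diethoxyprop-1-enyl]-4,4,5,5-tetramethyl-1,3,2-dioxaborolane | CCOC(OCC)/C=C/B1OC(C)(C)C(C)(C)O1 | starting material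
10 | 4-[(2R,3S)-5-[(E)-3,3-diethoxyprop-1-enyl]-3-(hydroxymethyl)-7-methoxy-2,3-dihydro-1-benzofuran-2-yl]-2-methoxyphenol | COc1cc([C@@H]2Oc3c(OC)cc(/C=C/C(OCC)OCC)cc3[C@H]2CO)ccc1O | intermediate
11 | balanophonin, (E)-3-[(2R,3S)-2-(4-hydroxy-3-methoxyphenyl)-3-(hydroxymethyl)-7-methoxy-2,3-dihydro-1-benzofuran-5-yl]prop-2-enal | COc1cc([C@@H]2Oc3c(OC)cc(/C=C/C=O)cc3[C@H]2CO)ccc1O | target

Total step count: 4. Longest linear sequence: 4 steps (1 → 4 → 7 → 8 → 11).

Steps most likely to fail

Step 2 (proposed new method). The aryl–rhodium species may fail to insert into the aromatic C2=C3 bond, so that protodeboronation of 5 outruns addition, or the two faces of the flat benzofuran may be poorly distinguished. The fallback makes the same aryl–C2 bond on a non-aromatic acceptor by known chemistry. It sets out from boronate 5 and, in place of 4, from commercial 1-(5-bromo-2-hydroxy-3-methoxyphenyl)ethanone. Condensation with Me2NCH(OMe)2 (toluene, 100 °C) should give (E)-1-(5-bromo-2-hydroxy-3-methoxyphenyl)-3-(dimethylamino)prop-2-en-1-one F1, which conc. HCl in CH2Cl2 closes to 6-bromo-8-methoxychromone F2. Hayashi–Miyaura 1,4-addition of 5 to this chromone with (R,R)-Ph-bod, the (1R,4R)-diene, as ligand and otherwise under the rhodium–diene conditions of step 2 (a known substrate class, kept near neutral so that the product does not open by retro-oxa-Michael reaction) should give (2R)-2-(4-acetoxy-3-methoxyphenyl)-6-bromo-8-methoxychroman-4-one F3. Oxidative ring contraction with PhI(OAc)2 and H2SO4 in HC(OMe)3 is a known edit of flavanones that leaves C2 untouched: the enol ether is iodinated at C3, the ring A carbon shifts from C4 to C3, and the former carbonyl carbon leaves the ring as the ester. It should give methyl (2R,3R)-2-(4-acetoxy-3-methoxyphenyl)-5-bromo-7-methoxy-2,3-dihydro-1-benzofuran-3-carboxylate F4, the methyl analogue of 7, and C3 can still be equilibrated to trans with DBU. Reduction of F4 under the conditions of step 3 comes back to the route at 8.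

Step 4. While the phenol is held as its phenoxide in the basic coupling, the dihydrofuran ring may open through the p-quinone methide, or the alkenylboronate may protodeboronate before transmetalation. The fallback sets out from 8. TBSCl and imidazole in DMF should give the bis(tert-butyldimethylsilyl) ether of 8 F5, which is coupled with 9 under the palladium conditions of step 4, now without a phenoxide, to the silylated diethyl acetal F6. n-Bu4NF buffered with AcOH (THF, 0 °C) removes both silyl groups and comes back to the route at 10, which the 1 M HCl stage of step 4 converts to 11.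

Step 1. After addition of the diazo ester, hydride shift may compete with aryl shift (simple homologation to a β-keto ester), or the electron-rich ring may be sulfonated during the H2SO4 dehydration. The fallback does not use 1 and 2; it sets out from commercial 4-bromo-2-methoxyphenol. Iodination ortho to the hydroxyl (NIS, cat. TsOH, MeCN) should give 4-bromo-2-iodo-6-methoxyphenol F7. Oxa-Michael addition to ethyl propiolate (N-methylmorpholine, CH2Cl2) should give ethyl (E)-3-(4-bromo-2-iodo-6-methoxyphenoxy)prop-2-enoate F8. Intramolecular Mizoroki–Heck reaction at the C–I bond (Pd(OAc)2, PPh3, K2CO3, DMF, 80 °C) closes the furan ring and comes back to the route at 4.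

Further compounds
F1 | step 2 | (E)-1-(5-bromo-2-hydroxy-3-methoxyphenyl)-3-(dimethylamino)prop-2-en-1-one | CN(C)/C=C/C(=O)c1cc(Br)cc(OC)c1O
F2 | step 2 | 6-bromo-8-methoxychromone (6-bromo-8-methoxy-4H-chromen-4-one) | COc1cc(Br)cc2c(=O)ccoc12
F3 | step 2 | (2R)-2-(4-acetoxy-3-methoxyphenyl)-6-bromo-8-methoxychroman-4-one | COc1cc([C@H]2CC(=O)c3cc(Br)cc(OC)c3O2)ccc1OC(C)=O
F4 | step 2 | methyl (2R,3R)-2-(4-acetoxy-3-methoxyphenyl)-5-bromo-7-methoxy-2,3-dihydro-1-benzofuran-3-carboxylate | COc1cc([C@@H]2Oc3c(OC)cc(Br)cc3[C@H]2C(=O)OC)ccc1OC(C)=O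
F5 | step 4 | bis(tert-butyldimethylsilyl) ether of 8 | COc1cc([C@@H]2Oc3c(OC)cc(Br)cc3[C@H]2CO[Si](C)(C)C(C)(C)C)ccc1O[Si](C)(C)C(C)(C)C
F6 | step 4 | bis(tert-butyldimethylsilyl) ether of 10 (silylated diethyl acetal) | COc1cc([C@@H]2Oc3c(OC)cc(/C=C/C(OCC)OCC)cc3[C@H]2CO[Si](C)(C)C(C)(C)C)ccc1O[Si](C)(C)C(C)(C)C
F7 | step 1 | 4-bromo-2-iodo-6-methoxyphenol | COc1cc(Br)cc(I)c1O
F8 | step 1 | ethyl (E)-3-(4-bromo-2-iodo-6-methoxyphenoxy)prop-2-enoate | CCOC(=O)/C=C/Oc1c(I)cc(Br)cc1OC
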